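**Retrosynthetic overview**
1. Target 11 ⇐ C1 dithioketal triol 10 (hydrolysis) ⇐ C4 ketone 9 (hydroxyl-directed reduction) ⇐ ketol 7 (enolate hydroxylation at C5). Ring oxygenation comes after ring closure.
2. The only ring is closed at C5–C6 by an enamine (aldolase-type) 6-enolendo aldol of a methyl ketone onto the erucoyl ketone of Z-enedione 6. The tertiary C6–OH is kept and C6 is set in this step.
3. 6 ⇐ conjugate addition of 2-erucoyl-1,3-dithiane 4 (C1 masked, C6 = erucate C1) to but-3-yn-2-one 5 (C2–C5); 4 ⇐ 1,3-dithiane 1 + methyl erucate 2.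

Assumption: the presumed biosynthesis is an erucoyl-primed polyketide whose carbocycle closes by aldol addition of an acetate-derived enol onto the fatty-acyl carbonyl with the tertiary hydroxyl kept, ring oxygenation following; ring atoms are numbered as in the target (C1 carbonyl, C2=C3, C4–C6 carbinols).

**Step 1**
Reactants: 1 1,3-dithiane; 2 methyl (13Z)-docos-13-enoate (methyl erucate)
Product: 4 (13Z)-1-(1,3-dithian-2-yl)docos-13-en-1-one, via 2-lithio-1,3-dithiane 3 (not isolated)
Conditions: n-BuLi (2.1 equiv), THF, −30 °C; then 2 (1.0 equiv), −78 → 0 °C; AcOH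
Reagents that add atoms: none
Why: Corey–Seebach acylation: the lithiated dithiane adds to the ester and the acidic 2-acyl dithiane is deprotonated at once by the second equivalent, which stops over-addition; the Z-alkene is inert and no stereocentre is formed.

**Step 2**
Reactants: 4 (13Z)-1-(1,3-dithian-2-yl)docos-13-en-1-one; 5 but-3-yn-2-one
Product: 6 (13Z)-1-{2-[(1Z)-3-oxobut-1-en-1-yl]-1,3-dithian-2-yl}docos-13-en-1-one
Conditions: LiN(SiMe3)2 (10 mol%), THF, −78 → −20 °C; AcOH at −78 °C; used at once
Reagents that add atoms: none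
Why: Michael addition of the soft, doubly sulfur-stabilised enolate of 4 to the ynone; the allenolate is protonated by further 4 on the side away from the bulky dithianyl group (net anti addition), giving the Z-enone, and the enolate of 4 is too weak a base to enolise the methyl ketone, so no racemic ring closure occurs.

**Step 3**
Reactants: 6 (13Z)-1-{2-[(1Z)-3-oxobut-1-en-1-yl]-1,3-dithian-2-yl}docos-13-en-1-one
Product: 7 (11R)-11-hydroxy-11-[(12Z)-henicos-12-en-1-yl]-1,5-dithiaspiro[5.5]undec-7-en-9-one
Conditions: (R)-proline (30 mol%), DMSO, 20 °C, 48 h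
Reagents that add atoms: none
Why: Proposed new method: the closest known reaction is the Hajos–Parrish–Eder–Sauer–Wiechert proline-catalysed 6-enolendo ketol cyclisation; proline condenses with the enone carbonyl to a 2-amino-diene (the only enolisable position is the methyl group), which attacks the erucoyl ketone (activated by two alpha sulfur atoms and flanked by a quaternary carbon, as in the Hajos–Parrish triketone) through the anti-enamine transition state with the acceptor oxygen pseudo-axial and hydrogen-bonded to the carboxylic acid and the C21 chain pseudo-equatorial; (S)-proline gives the (S)-carbinol in the Hajos–Parrish ketol, which has the same priority pattern, so (R)-proline should give the (R)-carbinol (target C6) here, and the tertiary alcohol cannot dehydrate towards the quaternary thioketal carbon.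

**Step 4**
Reactants: 7 (11R)-11-hydroxy-11-[(12Z)-henicos-12-en-1-yl]-1,5-dithiaspiro[5.5]undec-7-en-9-one
Product: 9 (10S,11R)-10,11-dihydroxy-11-[(12Z)-henicos-12-en-1-yl]-1,5-dithiaspiro[5.5]undec-7-en-9-one, via dilithium alkoxide-dienolate 8 (not isolated)
Conditions: LiN(i-Pr)2 (2.3 equiv), THF, −78 °C (7 added to the base); then 3-phenyl-2-(phenylsulfonyl)oxaziridine (1.2 equiv), −78 °C; AcOH
Reagents that add atoms: 3-phenyl-2-(phenylsulfonyl)oxaziridine, O=S(=O)(N1OC1c1ccccc1)c1ccccc1
Why: Davis enolate hydroxylation: the cross-conjugated dienolate can form only at target C5, and the oxaziridine should attack anti to the C21 chain, which sits pseudo-axial on the neighbouring quaternary carbon, i.e. on the face of the C6 alkoxide, giving the cis-5,6-diol; at −78 °C the dithiane sulfur and the isolated alkene are not oxidised, and the preformed dianion cannot undergo retro-aldol.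

**Step 5**
Reactants: 9 (10S,11R)-10,11-dihydroxy-11-[(12Z)-henicos-12-en-1-yl]-1,5-dithiaspiro[5.5]undec-7-en-9-one
Product: 10 (7R,8R,9S)-7-[(12Z)-henicos-12-en-1-yl]-1,5-dithiaspiro[5.5]undec-10-ene-7,8,9-triol
Conditions: Me4NBH(OAc)3 (5 equiv), MeCN/AcOH 1:1, −30 °C
Reagents that add atoms: none
Why: Evans–Saksena hydroxyl-directed reduction: the acetoxyborohydride bound on the face of the cis-diol (the tertiary OH is beta to the ketone) delivers hydride intramolecularly to target C4 from that face, so the new C4–OH is anti to C6–OH and trans to C5–OH; reduction is 1,2 only, and the dithiane and alkene are untouched.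

**Step 6**
Reactants: 10 (7R,8R,9S)-7-[(12Z)-henicos-12-en-1-yl]-1,5-dithiaspiro[5.5]undec-10-ene-7,8,9-triol
Product: 11 (4S,5R,6R)-4,5,6-trihydroxy-6-[(12Z)-henicos-12-en-1-yl]cyclohex-2-en-1-one (target)
Conditions: MeI (10 equiv), CaCO3, MeCN/H2O 9:1, 40 °C
Reagents that add atoms: water, O
Why: Dithioketal hydrolysis by S-methylation (Fétizon–Jurion conditions): the sulfonium leaves as a thionium ion that water converts into the C1 ketone, which is then conjugated with C2=C3; the buffered neutral medium leaves the three carbinols and the Z-alkene alone, excess MeI traps the released thiol, and no stereocentre is alpha to the new ketone with a hydrogen, so nothing epimerises.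

**Compound list**
1 | 1,3-dithiane | C1CSCSC1 | starting material
2 | methyl (13Z)-docos-13-enoate (methyl erucate) | CCCCCCCC/C=C\CCCCCCCCCCCC(=O)OC | starting material
3 | 2-lithio-1,3-dithiane | [Li]C1SCCCS1 | intermediate (not isolated)
4 | (13Z)-1-(1,3-dithian-2-yl)docos-13-en-1-one | CCCCCCCC/C=C\CCCCCCCCCCCC(=O)C1SCCCS1 | intermediate
5 | but-3-yn-2-one | CC(=O)C#C | starting material
6 | (13Z)-1-{2-[(1Z)-3-oxobut-1-en-1-yl]-1,3-dithian-2-yl}docos-13-en-1-one | CCCCCCCC/C=C\CCCCCCCCCCCC(=O)C1(/C=C\C(C)=O)SCCCS1 | intermediate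
7 | (11R)-11-hydroxy-11-[(12Z)-henicos-12-en-1-yl]-1,5-dithiaspiro[5.5]undec-7-en-9-one | CCCCCCCC/C=C\CCCCCCCCCCC[C@]1(O)C2(SCCCS2)C=CC(=O)C1 | intermediate
8 | dilithium (11R)-11-[(12Z)-henicos-12-en-1-yl]-11-oxido-1,5-dithiaspiro[5.5]undeca-7,9-dien-9-olate | [Li+].[Li+].CCCCCCCC/C=C\CCCCCCCCCCC[C@]1([O-])C2(SCCCS2)C=CC([O-])=C1 | intermediate (not isolated)
9 | (10S,11R)-10,11-dihydroxy-11-[(12Z)-henicos-12-en-1-yl]-1,5-dithiaspiro[5.5]undec-7-en-9-one | CCCCCCCC/C=C\CCCCCCCCCCC[C@]1(O)C2(SCCCS2)C=CC(=O)[C@H]1O | intermediate
10 | (7R,8R,9S)-7-[(12Z)-henicos-12-en-1-yl]-1,5-dithiaspiro[5.5]undec-10-ene-7,8,9-triol | CCCCCCCC/C=C\CCCCCCCCCCC[C@]1(O)C2(SCCCS2)C=C[C@H](O)[C@H]1O | intermediate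
11 | (4S,5R,6R)-4,5,6-trihydroxy-6-[(12Z)-henicos-12-en-1-yl]cyclohex-2-en-1-one | CCCCCCCC/C=C\CCCCCCCCCCC[C@]1(O)C(=O)C=C[C@H](O)[C@H]1O | target

**Totals**
Total steps: 6. Longest linear sequence: 6 (1 or 2 → 11).

**Steps most likely to fail, and fallbacks**

Step 3 is the largest risk: the rate, the ee and the sense of induction of the proline aldol on this substrate are inferred by analogy and are untested. The fallback sets out from 6: KOC(CH3)3 (5 mol%) in THF/t-BuOH at −20 °C closes the same ring under thermodynamic control to give racemic 11-hydroxy-11-[(12Z)-henicos-12-en-1-yl]-1,5-dithiaspiro[5.5]undec-7-en-9-one F1. The enantiomers are separated by preparative chromatography on a chiral phase, and the (S)-enantiomer is re-racemised with the same base through retro-aldol/aldol and recycled. The (R)-enantiomer is 7, where the route is rejoined.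

Step 2 may give the E-enone, which cannot cyclise, or some premature racemic ring closure. The fallback sets out from 4: its sodium enolate (NaH, THF, 0 °C) displaces methoxide from (E)-4-methoxybut-3-en-2-one by addition–elimination with retention, giving (13Z)-1-{2-[(1E)-3-oxobut-1-en-1-yl]-1,3-dithian-2-yl}docos-13-en-1-one F2. This is stable to base because it cannot reach the ketone. Irradiation at 365 nm in MeCN (enone n–π* band; the chain alkene does not absorb) then isomerises it to the Z-enone, and the route is rejoined at 6.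

Step 4 may suffer retro-aldol of the lithium alkoxide, the wrong facial selectivity, or sulfur oxidation. The fallback sets out from 7 and avoids strong base: nitrosobenzene with (R)-proline in DMSO at 0 °C performs a catalyst-controlled enamine α-aminoxylation. (S)-Proline gives the (R)-aminooxy ketone from cyclohexanone, so the (R)-catalyst should set the (S) centre required here. The product is (10S,11R)-10-(anilinooxy)-11-hydroxy-11-[(12Z)-henicos-12-en-1-yl]-1,5-dithiaspiro[5.5]undec-7-en-9-one F3. N–O cleavage with CuSO4 (30 mol%) in MeOH at 0 °C returns to the route at 9.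

**Further compounds**
F1 | step 3 | racemic 11-hydroxy-11-[(12Z)-henicos-12-en-1-yl]-1,5-dithiaspiro[5.5]undec-7-en-9-one | CCCCCCCC/C=C\CCCCCCCCCCCC1(O)C2(SCCCS2)C=CC(=O)C1
F2 | step 2 | (13Z)-1-{2-[(1E)-3-oxobut-1-en-1-yl]-1,3-dithian-2-yl}docos-13-en-1-one | CCCCCCCC/C=C\CCCCCCCCCCCC(=O)C1(/C=C/C(C)=O)SCCCS1
F3 | step 4 | (10S,11R)-10-(anilinooxy)-11-hydroxy-11-[(12Z)-henicos-12-en-1-yl]-1,5-dithiaspiro[5.5]undec-7-en-9-one | CCCCCCCC/C=C\CCCCCCCCCCC[C@]1(O)C2(SCCCS2)C=CC(=O)[C@H]1ONc1ccccc1
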